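The bond between oxolane ring carbon C4 and the exocyclic carbinol carbon is made as a C=C bond. The step exploits that C4 stands next to C5, the ring OCH2 carbon. Carried as a lactone carbonyl, C5 acidifies C4–H of a trans-4-methyl-5-arylbutyrolactone. One-flask aldol condensation with veratraldehyde joins both halves and fixes the E geometry (aryl cis to C3). A plain aldol addition would enter trans to the C3 methyl group and give the wrong epimer. Once the carbonyl is reduced to CH2, one syn hydroboration anti to that methyl group converts the alkene geometry into both missing stereocentres, with hydrogen reaching C4 last.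

Key step: step 4

Numbering used for the ring: O1, C2 (aryl), C3 (methyl), C4 (side chain), C5 (OCH2).

Assumption: the S-configured phosphoric acid of step 1 is taken to steer the crotyl group to the Si face of the aldehyde. If the sense proved opposite, the R acid would be used and nothing else would change.

Step 1
Reactants: 1 3,4-dimethoxybenzaldehyde (veratraldehyde); 2 (E)-crotylboronic acid pinacol ester
Product: 4 (1S,2S)-1-(3,4-dimethoxyphenyl)-2-methylbut-3-en-1-ol, via pinacol borate ester 3 (not isolated)
Conditions: (S)-TRIP [(S)-3,3'-bis(2,4,6-triisopropylphenyl)-1,1'-binaphthyl-2,2'-diyl hydrogen phosphate, 5 mol%], toluene, −30 °C; aq. NaHCO3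
Reagents that add atoms: none
Why: Chiral-phosphoric-acid-catalysed crotylboration through a closed chair (Zimmerman–Traxler type) transition state, in which the E geometry of 2 becomes the anti relationship and the catalyst-bound boronate should reach the Si face of 1, so that both stereocentres (1S,2S) are set here.

Step 2
Reactants: 4 (1S,2S)-1-(3,4-dimethoxyphenyl)-2-methylbut-3-en-1-ol
Product: 6 (1S,2S)-1-(3,4-dimethoxyphenyl)-2-methylbutane-1,4-diol, via bis(9-BBN) adduct 5 (not isolated)
Conditions: 9-BBN (2.5 equiv), THF, 0 °C to rt; NaOH, H2O2, 0 °C to rt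
Reagents that add atoms: 9-borabicyclo[3.3.1]nonane (9-BBN), B1C2CCCC1CCC2 (boron groups of 5 only); hydrogen peroxide, OO (new hydroxyl oxygen)
Why: Hydroboration–oxidation, in which the first equivalent of 9-BBN is consumed by the hydroxyl group, the second adds anti-Markovnikov to the terminal alkene, and alkaline peroxide replaces boron by hydroxyl without touching either stereocentre.

Step 3
Reactants: 6 (1S,2S)-1-(3,4-dimethoxyphenyl)-2-methylbutane-1,4-diol
Product: 8 (4S,5S)-5-(3,4-dimethoxyphenyl)-4-methyloxolan-2-one, via lactol 7 (not isolated)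
Conditions: TEMPO (0.2 equiv), PhI(OAc)2 (2.5 equiv), CH2Cl2, rt
Reagents that add atoms: none
Why: Oxoammonium-mediated oxidative lactonisation, in which the unhindered primary alcohol is oxidised first, the aldehyde closes to lactol 7 with the benzylic hydroxyl group and is oxidised on, so the benzylic C–O bond is never broken.

Step 4
Reactants: 8 (4S,5S)-5-(3,4-dimethoxyphenyl)-4-methyloxolan-2-one; 1 3,4-dimethoxybenzaldehyde
Product: 12 (3E,4S,5S)-5-(3,4-dimethoxyphenyl)-3-[(3,4-dimethoxyphenyl)methylidene]-4-methyloxolan-2-one, via lithium enolate 9 (not isolated), via lithium aldolate 10 (not isolated), via aldol acetate 11 (not isolated)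
Conditions: LiN(SiMe3)2, THF, −78 °C; 1, −78 °C; Ac2O, −78 to 0 °C; DBU, 0 °C to rt
Reagents that add atoms: LiN(SiMe3)2, [Li+].C[Si](C)(C)[N-][Si](C)(C)C (lithium of 9 and 10 only); acetic anhydride, CC(=O)OC(C)=O (acetyl group of 11 only)
Why: LiN(SiMe3)2 removes a proton from lactone C3 (the future ring carbon C4), enolate 9 adds to the non-enolisable aldehyde 1, aldolate 10 is trapped as acetate 11 and DBU expels acetate by E1cB elimination, which together is the classical aldol condensation used for α-arylidene butyrolactones. No ring is closed and no new stereocentre is kept: the two transient centres of 10 and 11 (addition anti to the methyl group, carbinol centre unselective) are erased, so all aldol diastereomers converge on one alkene. The stereochemical element created is the double-bond geometry, and the lactone carbonyl controls it: in the enolate that loses acetate the aryl group turns away from the carbonyl oxygen, which leaves the vinyl hydrogen syn to C=O and the aryl group cis to the methyl-bearing carbon (E), while the methyl group escapes allylic 1,3-strain by going pseudo-axial. The step needs cross- over self-condensation, secured by complete enolisation before 1 is added, and an exocyclic over an endocyclic double bond, secured by short exposure to an amidine base at or below room temperature. The two stereocentres of 8 are not acidic and should pass through unchanged.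

Step 5
Reactants: 12 (3E,4S,5S)-5-(3,4-dimethoxyphenyl)-3-[(3,4-dimethoxyphenyl)methylidene]-4-methyloxolan-2-one
Product: 13 (1S,2S,3E)-1-(3,4-dimethoxyphenyl)-3-[(3,4-dimethoxyphenyl)methylidene]-2-methylbutane-1,4-diol
Conditions: iBu2AlH (3 equiv), CH2Cl2, −78 to 0 °C; aq. potassium sodium tartrate
Reagents that add atoms: none
Why: 1,2-Reduction of an α,β-unsaturated lactone by an electrophilic aluminium hydride, which should leave the conjugated double bond, its E geometry and both stereocentres untouched.

Step 6
Reactants: 13 (1S,2S,3E)-1-(3,4-dimethoxyphenyl)-3-[(3,4-dimethoxyphenyl)methylidene]-2-methylbutane-1,4-diol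
Product: 15 (2S,3S,4E)-2-(3,4-dimethoxyphenyl)-4-[(3,4-dimethoxyphenyl)methylidene]-3-methyloxolane, via primary mesylate 14 (not isolated)
Conditions: MsCl (1.05 equiv), Et3N (3 equiv), CH2Cl2, −20 °C to rt
Reagents that add atoms: methanesulfonyl chloride, CS(=O)(=O)Cl (mesyl group of 14 only)
Why: Chemoselective mesylation of the unhindered primary allylic alcohol followed by 5-exo-tet intramolecular Williamson-type etherification by the benzylic hydroxyl group, so the benzylic C–O bond keeps its configuration and the former carbonyl carbon ends as the ring OCH2 group.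

Step 7
Reactants: 15 (2S,3S,4E)-2-(3,4-dimethoxyphenyl)-4-[(3,4-dimethoxyphenyl)methylidene]-3-methyloxolane
Product: 17 (2S,3S,4R)-2-(3,4-dimethoxyphenyl)-4-[(R)-(3,4-dimethoxyphenyl)(hydroxy)methyl]-3-methyloxolane, via benzylic borane 16 (not isolated)
Conditions: BH3·THF, THF, 0 °C to rt; NaOH, H2O2, 0 °C
Reagents that add atoms: borane–tetrahydrofuran, B.C1CCOC1 (boron of 16 only); hydrogen peroxide, OO (carbinol oxygen)
Why: Hydroboration–oxidation, in which the four-centre syn addition puts boron on the less substituted benzylic carbon and hydrogen on C4 from the face anti to the pseudo-axial C3 methyl group, which turns the side chain cis to that methyl group (4R) and, because the aryl group lies cis to C3 in the E alkene, should give the R carbinol after oxidation with retention.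

Compound list
1 | 3,4-dimethoxybenzaldehyde (veratraldehyde) | COc1ccc(C=O)cc1OC | starting material
2 | (E)-crotylboronic acid pinacol ester | C/C=C/CB1OC(C)(C)C(C)(C)O1 | starting material
3 | pinacol borate ester of alcohol 4 | COc1ccc([C@@H](OB2OC(C)(C)C(C)(C)O2)[C@@H](C)C=C)cc1OC | intermediate
4 | (1S,2S)-1-(3,4-dimethoxyphenyl)-2-methylbut-3-en-1-ol (anti) | COc1ccc([C@@H](O)[C@@H](C)C=C)cc1OC | intermediate
5 | bis(9-BBN) adduct of 4 (O-borinate and terminal C-borane) | COc1ccc([C@@H](OB2C3CCCC2CCC3)[C@@H](C)CCB2C3CCCC2CCC3)cc1OC | intermediate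
6 | (1S,2S)-1-(3,4-dimethoxyphenyl)-2-methylbutane-1,4-diol | COc1ccc([C@@H](O)[C@@H](C)CCO)cc1OC | intermediate
7 | (4S,5S)-5-(3,4-dimethoxyphenyl)-4-methyloxolan-2-ol (lactol, anomers) | COc1ccc([C@H]2OC(O)C[C@@H]2C)cc1OC | intermediate
8 | (4S,5S)-5-(3,4-dimethoxyphenyl)-4-methyloxolan-2-one (trans lactone) | COc1ccc([C@H]2OC(=O)C[C@@H]2C)cc1OC | intermediate
9 | lithium enolate of 8 | COc1ccc([C@H]2OC([O-])=C[C@@H]2C)cc1OC.[Li+] | intermediate
10 | lithium aldolate, side chain trans to methyl, carbinol centre undefined | COc1ccc([C@H]2OC(=O)[C@@H](C([O-])c3ccc(OC)c(OC)c3)[C@@H]2C)cc1OC.[Li+] | intermediate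
11 | aldol acetate, side chain trans to methyl, acetoxy centre undefined | COc1ccc([C@H]2OC(=O)[C@@H](C(OC(C)=O)c3ccc(OC)c(OC)c3)[C@@H]2C)cc1OC | intermediate
12 | (3E,4S,5S)-5-(3,4-dimethoxyphenyl)-3-[(3,4-dimethoxyphenyl)methylidene]-4-methyloxolan-2-one | COc1ccc([C@H]2OC(=O)/C(=C/c3ccc(OC)c(OC)c3)[C@@H]2C)cc1OC | intermediate
13 | (1S,2S,3E)-1-(3,4-dimethoxyphenyl)-3-[(3,4-dimethoxyphenyl)methylidene]-2-methylbutane-1,4-diol | COc1ccc([C@@H](O)[C@@H](C)/C(CO)=C\c2ccc(OC)c(OC)c2)cc1OC | intermediate
14 | primary allylic mesylate of 13 | COc1ccc([C@@H](O)[C@@H](C)/C(COS(C)(=O)=O)=C\c2ccc(OC)c(OC)c2)cc1OC | intermediate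
15 | (2S,3S,4E)-2-(3,4-dimethoxyphenyl)-4-[(3,4-dimethoxyphenyl)methylidene]-3-methyloxolane | COc1ccc([C@H]2OC/C(=C/c3ccc(OC)c(OC)c3)[C@@H]2C)cc1OC | intermediate
16 | benzylic monoalkylborane, boron in place of the carbinol oxygen of 17 | COc1ccc([C@H]2OC[C@H]([C@@H](B)c3ccc(OC)c(OC)c3)[C@@H]2C)cc1OC | intermediate
17 | (2S,3S,4R)-2-(3,4-dimethoxyphenyl)-4-[(R)-(3,4-dimethoxyphenyl)(hydroxy)methyl]-3-methyloxolane | COc1ccc([C@H]2OC[C@H]([C@@H](O)c3ccc(OC)c(OC)c3)[C@@H]2C)cc1OC | target

Total step count: 7. Longest linear sequence: 7 steps (1 to 17); aldehyde 1 enters twice, in steps 1 and 4.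

Steps most likely to fail

Step 7. Facial discrimination may be insufficient, because the C2 aryl group sits on the face that borane must attack. Some boron may also be placed on the ring carbon and then be lost by β-alkoxy elimination. The fallback sets out from 12 and comes back at 17.
- Copper-catalysed conjugate borylation (CuCl, NaOtBu, a Josiphos-type ferrocenyl diphosphine of the matching sense, B2pin2, MeOH, THF) would place boron on the benzylic carbon under ligand control. The copper enolate would be protonated anti to the methyl group, giving the 3,4-cis β-boryl lactone F1.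
- NaBO3·4H2O would convert it with retention into the β-hydroxy lactone F2, and LiBH4 would open this to the triol F3.
- TsCl in pyridine would give the primary tosylate F4. NaH would close it through the benzylic hydroxyl group that forms the five-membered ring rather than the four-membered one.

Step 4. The E/Z ratio may erode, the aldolate may revert before it is acetylated, or the base may move the double bond into the ring and erase the methyl-bearing stereocentre. The fallback sets out from 8 and comes back at 12.
- LiN(iPr)2 (2 equiv) and ClP(O)(OEt)2 in THF would give, by enol phosphate to phosphonate rearrangement, the α-diethylphosphono lactone F5.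
- This would join 1 through the same carbon atoms in a Horner–Wadsworth–Emmons olefination under Masamune–Roush conditions (LiCl, DBU, MeCN).

Step 6. The electron-rich cinnamyl-type mesylate may ionise to an allyl cation. That would cost the alkene geometry or allow closure at the benzylic terminus in an SN2′ sense. The fallback sets out from 12 and comes back at 15, bypassing the diol.
- iBu2AlH (1.1 equiv, toluene, −78 °C) would stop at the α-arylidene lactol F6.
- Ionic hydrogenation (Et3SiH, BF3·OEt2, CH2Cl2, −78 °C) would deliver hydride to the oxocarbenium carbon.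

Further compounds
F1 | step 7 | 3,4-cis lactone carrying a pinacol boronate in place of the carbinol oxygen of F2 | COc1ccc([C@H]2OC(=O)[C@H]([C@@H](B3OC(C)(C)C(C)(C)O3)c3ccc(OC)c(OC)c3)[C@@H]2C)cc1OC
F2 | step 7 | (3S,4S,5S)-5-(3,4-dimethoxyphenyl)-3-[(R)-(3,4-dimethoxyphenyl)(hydroxy)methyl]-4-methyloxolan-2-one | COc1ccc([C@H]2OC(=O)[C@H]([C@@H](O)c3ccc(OC)c(OC)c3)[C@@H]2C)cc1OC
F3 | step 7 | (1R,2R,3S,4S)-1,4-bis(3,4-dimethoxyphenyl)-2-(hydroxymethyl)-3-methylbutane-1,4-diol | COc1ccc([C@@H](O)[C@@H](C)[C@H](CO)[C@@H](O)c2ccc(OC)c(OC)c2)cc1OC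
F4 | step 7 | primary tosylate of triol F3 | COc1ccc([C@@H](O)[C@@H](C)[C@H](COS(=O)(=O)c2ccc(C)cc2)[C@@H](O)c2ccc(OC)c(OC)c2)cc1OC
F5 | step 4 | diethyl [(4R,5S)-5-(3,4-dimethoxyphenyl)-4-methyl-2-oxooxolan-3-yl]phosphonate (C3 epimers) | COc1ccc([C@H]2OC(=O)C(P(=O)(OCC)OCC)[C@@H]2C)cc1OC
F6 | step 6 | (3E,4S,5S)-5-(3,4-dimethoxyphenyl)-3-[(3,4-dimethoxyphenyl)methylidene]-4-methyloxolan-2-ol (anomers) | COc1ccc([C@H]2OC(O)/C(=C/c3ccc(OC)c(OC)c3)[C@@H]2C)cc1OC
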